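**Strategy.** Ring labels: A is the left 3,5-dihydroxyphenoxy ring, B the outer ring of the dibenzodioxin, C the central ring, D the outer dibenzofuran ring and E the right phenoxy ring. Ring B is disconnected to a Fischer carbene: its carbon bearing O–ring A and its carbon bearing the hydroxyl beside the dioxin are para and flank the two dioxin carbons, a Dötz hydroquinone-monoether pattern with the dioxin C=C as alkene. One benzannulation of a methoxy(1,4-dioxin-2-yl)carbene chromium complex, already fused to the complete C/D/E dibenzofuran, with ethynylboronic acid pinacol ester and a CO ligand makes ring B with phenol, methoxy and boryl carbons all distinguished.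

Key step: step 13

Remark: the target has no stereocentre and no stereogenic axis and is achiral, so there is no enantiomer to select; the only stereocentre on the way (the hemiketal carbon of 3 and 4) is racemic and disappears in step 3.

**Route**

Step 1
Reactants: 1 3,4-dihydroxy-5-methoxybenzaldehyde; 2 ethyl 3-bromo-2-oxopropanoate
Product: 3 ethyl 7-formyl-2-hydroxy-5-methoxy-2,3-dihydro-1,4-benzodioxine-2-carboxylate (racemic hemiketal)
Conditions: KHCO3, DMF, 0 °C → rt
Reagents that add atoms: none
Why: Williamson etherification then ring-closing hemiketalisation: hydrogencarbonate ionises only the 4-hydroxyl (para to CHO), so this oxygen takes the CH2Br carbon and the 3-hydroxyl then adds to the very electrophilic keto ester carbonyl in a six-membered ring closure, which puts the carboxylate-bearing carbon on the oxygen meta to CHO (the later bay-side oxygen of ring C); the hemiketal carbon forms as a racemate and is planarised in step 3.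

Step 2
Reactants: 3 ethyl 7-formyl-2-hydroxy-5-methoxy-2,3-dihydro-1,4-benzodioxine-2-carboxylate
Product: 4 ethyl 7-(formyloxy)-2-hydroxy-5-methoxy-2,3-dihydro-1,4-benzodioxine-2-carboxylate (racemic)
Conditions: mCPBA, CH2Cl2, 0 °C → rt
Reagents that add atoms: 3-chloroperbenzoic acid, OOC(=O)c1cccc(Cl)c1
Why: Baeyer–Villiger (Dakin-type) oxidation in which the aryl group, activated by the para alkoxy oxygen as in 3,4,5-trialkoxybenzaldehydes, migrates in the Criegee adduct to give the aryl formate; it is run on the hemiketal because the later vinylogous-carbonate oxygen would be a much weaker para donor.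

Step 3
Reactants: 4 ethyl 7-(formyloxy)-2-hydroxy-5-methoxy-2,3-dihydro-1,4-benzodioxine-2-carboxylate
Product: 6 ethyl 7-hydroxy-5-methoxy-1,4-benzodioxine-2-carboxylate, via dioxin formate ester 5 (not isolated)
Conditions: TsOH·H2O (cat.), toluene, reflux (Dean–Stark); then K2CO3 (cat.), EtOH, 0 °C
Reagents that add atoms: none
Why: Acid-catalysed E1 dehydration of the cyclic hemiketal through its oxocarbenium ion gives the ester-conjugated enol ether (the reaction type by which 2-hydroxy-1,4-benzodioxanes give benzodioxines and ulosonate hemiketals give glycals), so the dioxin double bond needs no later dehydrogenation in the presence of electron-rich rings, and carbonate-catalysed transesterification then frees the phenol from its formate.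

Step 4
Reactants: 6 ethyl 7-hydroxy-5-methoxy-1,4-benzodioxine-2-carboxylate
Product: 7 ethyl 8-bromo-7-hydroxy-5-methoxy-1,4-benzodioxine-2-carboxylate
Conditions: NBS (1.0 equiv), MeCN, −20 → 0 °C
Reagents that add atoms: N-bromosuccinimide, O=C1CCC(=O)N1Br
Why: Electrophilic aromatic bromination of the phenol: C-8 is ortho to OH, para to the methoxy donor and flanked only by the ring oxygen O-1, whereas C-6 is shielded by the methoxy methyl turned towards it and is para only to O-1, a weak donor because it carries the acrylate carbon, so bromine is expected at C-8 (the assignment would be checked by NOE between H-6 and OCH3).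

Step 5
Reactants: 8 2,6-difluoro-4-methoxybenzaldehyde
Product: 9 2-fluoro-4,6-dimethoxybenzaldehyde
Conditions: NaOMe (1.0 equiv), MeOH/THF, 0 °C → rt
Reagents that add atoms: sodium methoxide, [Na+].[O-]C
Why: Nucleophilic aromatic substitution (SNAr) of a fluorine ortho to the formyl group; the first methoxy group deactivates the ring, so one equivalent of methoxide should stop at mono-exchange.

Step 6
Reactants: 7 ethyl 8-bromo-7-hydroxy-5-methoxy-1,4-benzodioxine-2-carboxylate; 9 2-fluoro-4,6-dimethoxybenzaldehyde
Product: 10 ethyl 8-bromo-7-(2-formyl-3,5-dimethoxyphenoxy)-5-methoxy-1,4-benzodioxine-2-carboxylate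
Conditions: Cs2CO3, DMSO, 90 °C
Reagents that add atoms: none
Why: SNAr diaryl ether synthesis through a Meisenheimer adduct stabilised by the ortho formyl group; fluoride is the only leaving group, and the aryl bromide and the enol-ether ester are inert to carbonate in dry DMSO.

Step 7
Reactants: 10 ethyl 8-bromo-7-(2-formyl-3,5-dimethoxyphenoxy)-5-methoxy-1,4-benzodioxine-2-carboxylate
Product: 12 ethyl 8-bromo-7-(2-hydroxy-3,5-dimethoxyphenoxy)-5-methoxy-1,4-benzodioxine-2-carboxylate, via aryl formate 11 (not isolated)
Conditions: mCPBA (1.1 equiv), CH2Cl2, 0 °C; then K2CO3 (cat.), EtOH, 0 °C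
Reagents that add atoms: 3-chloroperbenzoic acid, OOC(=O)c1cccc(Cl)c1
Why: Baeyer–Villiger (Dakin-type) oxidation of a 2,4,6-trioxygenated benzaldehyde, whose very electron-rich aryl group migrates fast at 0 °C so that the peracid is consumed before it can attack the acrylate-type dioxin double bond, followed by mild transesterification of the formate.

Step 8
Reactants: 13 1-iodo-3,5-dimethoxybenzene; 14 1,3,5-trimethoxybenzene
Product: 16 (3,5-dimethoxyphenyl)(2,4,6-trimethoxyphenyl)iodonium 4-methylbenzenesulfonate, via hydroxy(tosyloxy)iodoarene 15 (not isolated)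
Conditions: mCPBA, TsOH·H2O, MeCN, 77 °C; then 14, rt
Reagents that add atoms: 4-methylbenzenesulfonic acid monohydrate, Cc1ccc(S(=O)(=O)O)cc1.O
Why: One-pot diaryliodonium synthesis: peracid oxidation in the presence of the sulfonic acid gives the iodine(III) species, which undergoes electrophilic ligand exchange with 1,3,5-trimethoxybenzene much faster than with the doubly flanked positions of its own ring.

Step 9
Reactants: 12 ethyl 8-bromo-7-(2-hydroxy-3,5-dimethoxyphenoxy)-5-methoxy-1,4-benzodioxine-2-carboxylate; 16 (3,5-dimethoxyphenyl)(2,4,6-trimethoxyphenyl)iodonium 4-methylbenzenesulfonate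
Product: 17 ethyl 8-bromo-7-[2-(3,5-dimethoxyphenoxy)-3,5-dimethoxyphenoxy]-5-methoxy-1,4-benzodioxine-2-carboxylate
Conditions: Cs2CO3, toluene, 50 °C
Reagents that add atoms: none
Why: Metal-free O-arylation of a phenoxide with a diaryliodonium salt (ligand exchange at iodine(III), then ligand coupling), which tolerates di-ortho-substituted phenols and the aryl bromide and transfers the 3,5-dimethoxyphenyl group because the electron-rich trimethoxyphenyl ligand stays on iodine.

Step 10
Reactants: 17 ethyl 8-bromo-7-[2-(3,5-dimethoxyphenoxy)-3,5-dimethoxyphenoxy]-5-methoxy-1,4-benzodioxine-2-carboxylate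
Product: 18 ethyl dioxino-dibenzofuran carboxylate (dibenzofuran with a 1,4-dioxin ring fused through oxygens at C-1 and C-2; CO2Et on the dioxin carbon bonded to O–C-1; OMe at C-3/C-7/C-9; 3,5-dimethoxyphenoxy at C-6)
Conditions: Pd(OAc)2 (5 mol%), PCy3·HBF4 (10 mol%), K2CO3, DMA, 130 °C
Reagents that add atoms: none
Why: Palladium(0)-catalysed intramolecular direct arylation: oxidative addition into the C-8–Br bond and carbonate-assisted concerted metalation–deprotonation of the only ring-D C–H ortho to the ether oxygen close the furan ring, so the biaryl bond lies next to the oxygen that carries the carboxylate-bearing dioxin carbon.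

Step 11
Reactants: 18 ethyl dioxino-dibenzofuran carboxylate
Product: 19 dioxino-dibenzofuran carboxylic acid (free acid of 18)
Conditions: LiOH·H2O, THF/H2O, rt; then 1 M HCl
Reagents that add atoms: lithium hydroxide, [Li+].[OH-]
Why: Saponification of the ester followed by acidification; 1,4-benzodioxine-2-carboxylates hydrolyse to stable acids without opening of the enol ether.

Step 12
Reactants: 19 dioxino-dibenzofuran carboxylic acid; 20 chromium hexacarbonyl
Product: 23 pentacarbonyl[methoxy(1,4-dioxin-2-yl)carbene]chromium complex fused to the C/D/E dibenzofuran, via acid chloride 21 (not isolated), via sodium acylpentacarbonylchromate 22 (not isolated)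
Conditions: Me2C=C(Cl)NMe2, CH2Cl2, 0 °C → rt; Na2[Cr(CO)5] (from 20 and sodium naphthalenide, THF, −78 → 0 °C), THF, −78 → 0 °C; Me3OBF4, CH2Cl2, 0 °C
Reagents that add atoms: trimethyloxonium tetrafluoroborate, C[O+](C)C.F[B-](F)(F)F
Why: Acylmetalate route to Fischer carbenes: the acid chloride, made under neutral conditions with the chloroenamine to spare the electron-rich rings from Vilsmeier-type attack, acylates the pentacarbonylchromate dianion at the metal, and the acyl chromate is O-methylated by the oxonium salt.

Step 13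
Reactants: 23 pentacarbonyl[methoxy(1,4-dioxin-2-yl)carbene]chromium complex; 24 ethynylboronic acid pinacol ester
Product: 26 pentacyclic B/C/D/E core with new ring B (free OH on the carbon next to the dioxin carbon bound to O–C-2; pinacolboryl ortho to that OH; OMe para to it), via tricarbonylchromium arene complex 25 (not isolated)
Conditions: THF (degassed), 50 °C; then air, rt
Reagents that add atoms: none
Why: Thermal loss of one cis CO lets the alkyne bind and insert with its unsubstituted carbon next to the carbene carbon, CO then inserts to give a chromium-bound dienylketene, 6π-electrocyclisation of this ketene onto the dioxin CH carbon and tautomerisation give the phenol as its Cr(CO)3 complex, and air removes the metal. The closest known reaction type is the Dötz benzannulation of alkenyl(alkoxy)carbene chromium complexes with 1-alkynylboronates, which places boron ortho to the new hydroxyl. Ring B is closed by electrocyclic ring closure (bond between the former CO carbon and the dioxin β-carbon) after the two bonds to the alkyne carbons have been made by insertion. No stereocentre is formed. The step needs (i) the alkyne orientation with the CH end next to the carbene carbon, secured by the size difference between H and the pinacolboryl group together with the directing effect of boron, (ii) ring B growing in the right orientation, secured by the carbene sitting on the dioxin carbon bonded to the oxygen at dibenzofuran C-1 as fixed in steps 1 and 4, and (iii) phenol formation in preference to cyclopentannulation, favoured by the alkoxy carbene, an ethereal solvent and moderate temperature.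

Step 14
Reactants: 26 pentacyclic core with new ring B; 16 (3,5-dimethoxyphenyl)(2,4,6-trimethoxyphenyl)iodonium 4-methylbenzenesulfonate
Product: 27 ring-A aryl ether of 26 (3,5-dimethoxyphenoxy in place of the ring-B OH; boronate retained)
Conditions: Cs2CO3, toluene (anhydrous), 45 °C
Reagents that add atoms: none
Why: Diaryliodonium O-arylation (ligand coupling at iodine(III)) under carbonate, which needs no copper or palladium and so leaves the aryl boronate untouched while arylating the hindered phenoxide.

Step 15
Reactants: 27 ring-A aryl ether boronate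
Product: 28 octamethyl ether of the target with a free hydroxyl on ring B (OH in place of the boryl group)
Conditions: H2O2 (30%), NaOH aq, THF, 0 °C
Reagents that add atoms: hydrogen peroxide, OO
Why: Oxidation of the aryl boronate by hydroperoxide (1,2-aryl shift from boron to oxygen, then B–O hydrolysis) turns the C–B bond into the second ring-B hydroxyl at the same carbon.

Step 16
Reactants: 28 octamethyl ether of the target
Product: 29 phlorofucofuroeckol A
Conditions: BBr3 (excess), CH2Cl2, −78 °C → rt; then MeOH, H2O (under argon)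
Reagents that add atoms: none
Why: Lewis-acid ether cleavage: BBr3 complexes each of the eight methoxy oxygens and bromide removes the methyl groups by SN2, while the diaryl ether, dibenzofuran and dibenzodioxin C–O bonds are not cleaved; hydrolysis of the aryl borates should release the nonaphenol.

**Compound list**

1 | 3,4-dihydroxy-5-methoxybenzaldehyde (5-hydroxyvanillin) | COc1cc(C=O)cc(O)c1O | starting material
2 | ethyl 3-bromo-2-oxopropanoate (ethyl bromopyruvate) | CCOC(=O)C(=O)CBr | starting material
3 | ethyl 7-formyl-2-hydroxy-5-methoxy-2,3-dihydro-1,4-benzodioxine-2-carboxylate (racemic) | CCOC(=O)C1(O)COc2c(OC)cc(C=O)cc2O1 | intermediate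
4 | ethyl 7-(formyloxy)-2-hydroxy-5-methoxy-2,3-dihydro-1,4-benzodioxine-2-carboxylate (racemic) | CCOC(=O)C1(O)COc2c(OC)cc(OC=O)cc2O1 | intermediate
5 | ethyl 7-(formyloxy)-5-methoxy-1,4-benzodioxine-2-carboxylate (not isolated) | CCOC(=O)C1=COc2c(OC)cc(OC=O)cc2O1 | intermediate
6 | ethyl 7-hydroxy-5-methoxy-1,4-benzodioxine-2-carboxylate | CCOC(=O)C1=COc2c(OC)cc(O)cc2O1 | intermediate
7 | ethyl 8-bromo-7-hydroxy-5-methoxy-1,4-benzodioxine-2-carboxylate | CCOC(=O)C1=COc2c(OC)cc(O)c(Br)c2O1 | intermediate
8 | 2,6-difluoro-4-methoxybenzaldehyde | COc1cc(F)c(C=O)c(F)c1 | starting material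
9 | 2-fluoro-4,6-dimethoxybenzaldehyde | COc1cc(F)c(C=O)c(OC)c1 | intermediate
10 | ethyl 8-bromo-7-(2-formyl-3,5-dimethoxyphenoxy)-5-methoxy-1,4-benzodioxine-2-carboxylate | CCOC(=O)C1=COc2c(OC)cc(Oc3cc(OC)cc(OC)c3C=O)c(Br)c2O1 | intermediate
11 | ethyl 8-bromo-7-[2-(formyloxy)-3,5-dimethoxyphenoxy]-5-methoxy-1,4-benzodioxine-2-carboxylate (not isolated) | CCOC(=O)C1=COc2c(OC)cc(Oc3cc(OC)cc(OC)c3OC=O)c(Br)c2O1 | intermediate
12 | ethyl 8-bromo-7-(2-hydroxy-3,5-dimethoxyphenoxy)-5-methoxy-1,4-benzodioxine-2-carboxylate | CCOC(=O)C1=COc2c(OC)cc(Oc3cc(OC)cc(OC)c3O)c(Br)c2O1 | intermediate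
13 | 1-iodo-3,5-dimethoxybenzene | COc1cc(I)cc(OC)c1 | starting material
14 | 1,3,5-trimethoxybenzene | COc1cc(OC)cc(OC)c1 | starting material
15 | [hydroxy(tosyloxy)iodo]-3,5-dimethoxybenzene (not isolated) | COc1cc(OC)cc(I(O)OS(=O)(=O)c2ccc(C)cc2)c1 | intermediate
16 | (3,5-dimethoxyphenyl)(2,4,6-trimethoxyphenyl)iodonium 4-methylbenzenesulfonate | COc1cc(OC)cc([I+]c2c(OC)cc(OC)cc2OC)c1.Cc1ccc(S(=O)(=O)[O-])cc1 | intermediate
17 | ethyl 8-bromo-7-[2-(3,5-dimethoxyphenoxy)-3,5-dimethoxyphenoxy]-5-methoxy-1,4-benzodioxine-2-carboxylate | CCOC(=O)C1=COc2c(OC)cc(Oc3cc(OC)cc(OC)c3Oc3cc(OC)cc(OC)c3)c(Br)c2O1 | intermediate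
18 | ethyl dioxino-dibenzofuran carboxylate (1,4-dioxin fused via O at dibenzofuran C-1/C-2, CO2Et on the carbon bonded to O–C-1; OMe at C-3, C-7, C-9; 3,5-dimethoxyphenoxy at C-6) | CCOC(=O)C1=COc2c(OC)cc3oc4c(Oc5cc(OC)cc(OC)c5)c(OC)cc(OC)c4c3c2O1 | intermediate
19 | dioxino-dibenzofuran carboxylic acid (free acid of 18) | OC(=O)C1=COc2c(OC)cc3oc4c(Oc5cc(OC)cc(OC)c5)c(OC)cc(OC)c4c3c2O1 | intermediate
20 | chromium hexacarbonyl | O=C=[Cr](=C=O)(=C=O)(=C=O)(=C=O)=C=O | starting material
21 | acid chloride of 19 (not isolated) | ClC(=O)C1=COc2c(OC)cc3oc4c(Oc5cc(OC)cc(OC)c5)c(OC)cc(OC)c4c3c2O1 | intermediate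
22 | sodium acylpentacarbonylchromate of 19 (not isolated) | [Na+].[O-]C(=[Cr](=C=O)(=C=O)(=C=O)(=C=O)=C=O)C1=COc2c(OC)cc3oc4c(Oc5cc(OC)cc(OC)c5)c(OC)cc(OC)c4c3c2O1 | intermediate
23 | pentacarbonyl[methoxy(1,4-dioxin-2-yl)carbene]chromium complex fused to the C/D/E dibenzofuran | COC(=[Cr](=C=O)(=C=O)(=C=O)(=C=O)=C=O)C1=COc2c(OC)cc3oc4c(Oc5cc(OC)cc(OC)c5)c(OC)cc(OC)c4c3c2O1 | intermediate
24 | ethynylboronic acid pinacol ester (2-ethynyl-4,4,5,5-tetramethyl-1,3,2-dioxaborolane) | C#CB1OC(C)(C)C(C)(C)O1 | starting material
25 | tricarbonylchromium complex of 26 (η6 on ring B, written with the metal fragment detached; not isolated) | COc1cc(B2OC(C)(C)C(C)(C)O2)c(O)c2c1Oc1c3c4c(OC)cc(OC)c(Oc5cc(OC)cc(OC)c5)c4oc3cc(OC)c1O2.O=C=[Cr](=C=O)=C=O | intermediate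
26 | pentacyclic B/C/D/E core with new ring B (free phenol, ortho pinacolboryl, para methoxy) | COc1cc(B2OC(C)(C)C(C)(C)O2)c(O)c2c1Oc1c3c4c(OC)cc(OC)c(Oc5cc(OC)cc(OC)c5)c4oc3cc(OC)c1O2 | intermediate
27 | ring-A aryl ether of 26 (boronate retained) | COc1cc(B2OC(C)(C)C(C)(C)O2)c(Oc6cc(OC)cc(OC)c6)c2c1Oc1c3c4c(OC)cc(OC)c(Oc5cc(OC)cc(OC)c5)c4oc3cc(OC)c1O2 | intermediate
28 | octamethyl ether of the target with free ring-B hydroxyl | COc1cc(O)c(Oc6cc(OC)cc(OC)c6)c2c1Oc1c3c4c(OC)cc(OC)c(Oc5cc(OC)cc(OC)c5)c4oc3cc(OC)c1O2 | intermediate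
29 | phlorofucofuroeckol A (achiral) | Oc1cc(O)cc(Oc2c(O)cc(O)c3c2Oc2c(O)cc4oc5c(Oc6cc(O)cc(O)c6)c(O)cc(O)c5c4c2O3)c1 | target

**Step count and risks**

Total step count: 16. Longest linear sequence: 14 steps (1–4, 6, 7, 9–16, from compound 1).

Steps most likely to fail:

Step 13 (benzannulation). The alkyne may insert in the reverse sense, the boryl group may be lost by protodeboronation during the reaction or the air work-up, or the vinylcarbene may be diverted to cyclopentannulation. The fallback sets out from 23. Benzannulation with ethynyltrimethylsilane (THF, 50 °C, then air) would give the ortho-silyl phenol F1. Fluoride (TBAF, THF) would give the silicon-free phenol F2. Magnesium-mediated ortho-formylation (MgCl2, Et3N, paraformaldehyde, MeCN, reflux) would give the salicylaldehyde F3. O-arylation with 16 (Cs2CO3, toluene) would give the aryl ether aldehyde F4. Baeyer–Villiger oxidation (mCPBA) would give the aryl formate F5, whose methanolysis (K2CO3, MeOH) comes back to the route at 28.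

Step 14 (O-arylation beside boron). Ligand coupling at a phenoxide shielded by the ortho boronate and the dioxin oxygen may be slow, so that base-induced loss of boron competes. The fallback sets out from 26. The C–B bond is oxidised first (H2O2, NaOH) to the ring-B diol F6. The less hindered hydroxyl (the one with an ortho hydrogen) is silylated under steric control (TIPSCl, imidazole) to the mono-silyl ether F7. The remaining hydroxyl is arylated with 16 (Cs2CO3, toluene) to the silyl-protected aryl ether F8. Desilylation (TBAF) comes back at 28.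

Step 4 (site of bromination). Substitution may take place at C-6 instead of, or as well as, C-8, or twice, which would put the furan C–C bond on the wrong side of ring C. The fallback sets out from 6 without a halogen. SNAr with 9 would give the bromine-free diaryl ether aldehyde F9. Baeyer–Villiger oxidation would give the aryl formate F10 and ethanolysis the phenol F11. O-arylation with 16 would give the triaryl ether F12. Oxidative palladium(II) double C–H coupling (Pd(OAc)2, PivOH, K2CO3, air, 120 °C), in which concerted metalation–deprotonation selects the more acidic C-8–H beside O-1, comes back at 18.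

**Further compounds**

F1 | step 13 | ortho-trimethylsilyl phenol (26 with SiMe3 in place of the boryl group) | COc1cc([Si](C)(C)C)c(O)c2c1Oc1c3c4c(OC)cc(OC)c(Oc5cc(OC)cc(OC)c5)c4oc3cc(OC)c1O2
F2 | step 13 | silicon-free ring-B phenol (H in place of the boryl group) | COc1ccc(O)c2c1Oc1c3c4c(OC)cc(OC)c(Oc5cc(OC)cc(OC)c5)c4oc3cc(OC)c1O2
F3 | step 13 | ring-B salicylaldehyde (CHO ortho to the phenol) | COc1cc(C=O)c(O)c2c1Oc1c3c4c(OC)cc(OC)c(Oc5cc(OC)cc(OC)c5)c4oc3cc(OC)c1O2
F4 | step 13 | ring-A aryl ether aldehyde | COc1cc(C=O)c(Oc6cc(OC)cc(OC)c6)c2c1Oc1c3c4c(OC)cc(OC)c(Oc5cc(OC)cc(OC)c5)c4oc3cc(OC)c1O2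
F5 | step 13 | ring-A aryl ether aryl formate | COc1cc(OC=O)c(Oc6cc(OC)cc(OC)c6)c2c1Oc1c3c4c(OC)cc(OC)c(Oc5cc(OC)cc(OC)c5)c4oc3cc(OC)c1O2
F6 | step 14 | ring-B diol (OH in place of the boryl group of 26) | COc1cc(O)c(O)c2c1Oc1c3c4c(OC)cc(OC)c(Oc5cc(OC)cc(OC)c5)c4oc3cc(OC)c1O2
F7 | step 14 | mono-triisopropylsilyl ether of F6 (silyl on the less hindered oxygen) | COc1cc(O[Si](C(C)C)(C(C)C)C(C)C)c(O)c2c1Oc1c3c4c(OC)cc(OC)c(Oc5cc(OC)cc(OC)c5)c4oc3cc(OC)c1O2
F8 | step 14 | ring-A aryl ether of F7 | COc1cc(O[Si](C(C)C)(C(C)C)C(C)C)c(Oc6cc(OC)cc(OC)c6)c2c1Oc1c3c4c(OC)cc(OC)c(Oc5cc(OC)cc(OC)c5)c4oc3cc(OC)c1O2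
F9 | step 4 | ethyl 7-(2-formyl-3,5-dimethoxyphenoxy)-5-methoxy-1,4-benzodioxine-2-carboxylate | CCOC(=O)C1=COc2c(OC)cc(Oc3cc(OC)cc(OC)c3C=O)cc2O1
F10 | step 4 | ethyl 7-[2-(formyloxy)-3,5-dimethoxyphenoxy]-5-methoxy-1,4-benzodioxine-2-carboxylate | CCOC(=O)C1=COc2c(OC)cc(Oc3cc(OC)cc(OC)c3OC=O)cc2O1
F11 | step 4 | ethyl 7-(2-hydroxy-3,5-dimethoxyphenoxy)-5-methoxy-1,4-benzodioxine-2-carboxylate | CCOC(=O)C1=COc2c(OC)cc(Oc3cc(OC)cc(OC)c3O)cc2O1
F12 | step 4 | ethyl 7-[2-(3,5-dimethoxyphenoxy)-3,5-dimethoxyphenoxy]-5-methoxy-1,4-benzodioxine-2-carboxylate | CCOC(=O)C1=COc2c(OC)cc(Oc3cc(OC)cc(OC)c3Oc3cc(OC)cc(OC)c3)cc2O1
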